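(The constants used here were set for the occasion.)

Read the constants first: they belong to one catalytic round with one side exit.

    substrate + free catalyst ⇌ catalyst intermediate A (K1 = 0.55 /M, k1 = 0.34 /M/s, Ea1 = 64.0 kJ/mol, ΔH1 = −9.00 kJ/mol)
    catalyst intermediate A → catalyst intermediate B (k2 = 13 /s, Ea2 = 78.0 kJ/mol)
    catalyst intermediate B → free catalyst + product (k3 = 0.12 /s, Ea3 = 86.0 kJ/mol)
    catalyst intermediate A + capture agent → trapped intermediate (k4 = 0.11 /M/s, Ea4 = 71.0 kJ/mol)
    (constants at 110 °C)

| setting | spring | noon |
|---|---|---|
| substrate | 0.64 M | 0.64 M |
| capture agent | 0.192 M | 0.192 M |
| free catalyst | 2.5 mol% | 2.5 mol% |
| temperature | 110 °C | 135 °C |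
| time | 4.0 min | 4.0 min |

1. which of these there is most of at the end, counted by the substrate in it, spring (trapped intermediate / product / substrate / catalyst intermediate B)
2. which of these there is most of at the end, counted by the substrate in it, noon (trapped intermediate / product / substrate / catalyst intermediate B)
3. amount of the one of these that there is most of at the end, in percent of the substrate charged, spring
4. amount of the one of these that there is most of at the end, in percent of the substrate charged, noon

- at 110 °C the constants are as listed, elsewhere as the activation energies and enthalpies make them

**The zero.** Take the point where substrate and product stand equal as the zero of the scale. Before it substrate leads, after it product. Catalyst intermediate B and trapped intermediate stay within the catalyst charge, 2.5 mol%, so watch substrate and product.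

**The law.** Hold catalyst intermediate A and catalyst intermediate B in a steady state. Let c be the charged catalyst concentration, 0.0160 M. Let S be the substrate charge, s the substrate present and r the release constant of catalyst intermediate B. Let a be the binding constant times the forward share of catalyst intermediate A. Two waits then add: c·t = ln(S/s)/a + (S−s)/r. At the crossing, the time τ is a binding wait, ln(2)/(a·c), plus a release wait, S/(2·r·c).

**Testing each constant.** Start with the capture step. In spring its pseudo-first-order rate constant on catalyst intermediate A is 0.0211 /s, far below the forward 13 /s, so a rough value will do. The spring back step, 0.618 /s, is also far below it, at 4.76%, so the equilibrium constant can be rough too. The binding and release constants each carry a whole wait, and the loading divides both waits. Know these three well.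

**The numbers.** For spring, a is 0.324 /M/s. The waits are 2.23 min and 2.78 min, so τ is 5.01 min. Carry this crossing time, the time at which substrate and product stand equal. It is later than the reading at 4.0 min, so substrate leads in spring.

For noon, the constants become 1.16 /M/s for binding, 58.2 /s forward, 0.627 /s for release, and 0.463 /M for the equilibrium. So a is 1.11 /M/s. The waits are 0.648 min and 0.532 min, and τ is 1.18 min. That is earlier than the reading, so product leads at noon. My reckoning stops at the leaders.

**The forecast.** It goes on to amounts: substrate at 58.8% for spring, product at 94.7% for noon. Its ground: “Intermediate A is in steady state”.

**The result.** Spring gives substrate at 58.8%, with product at 39.9%. Noon gives product at 94.9%, with substrate at 4.80%. Spring was read at 0.798 of its τ, and noon at 3.39 times its τ.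

**Earlier reading.** Read the noon flask at 1.0 min, holding amounts and temperature. Its τ stays 1.18 min, and this reading comes earlier than that, at 0.847 of τ. So substrate should lead. It does, with substrate at 56.6% against product at 42.4%. Product and substrate hold the same at 0.302 of the asked time, which is 1.21 min.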